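**Retrosynthetic overview**
1. Target ⇐ C1 ketone reduction ⇐ ketal hydrolysis ⇐ E-cinnamate made by Horner–Wadsworth–Emmons olefination of a 6β-O-phosphonoacetate, which is put on before C4 becomes a crowded carbinol.
2. 4α-OH/4β-CH3 ⇐ Wharton transposition of a 3α,4α-epoxy-2-ketone ⇐ Δ3-2-ketone ⇐ trans-fused 2,6-dione (C6=O from hydroboration of C6=C7; C5 and C7 set by equilibration next to C6=O).
3. Ring A ⇐ anionic oxy-Cope rearrangement of a propenyl bicyclo[2.2.2]octenol: C4–C5 forms while the C2–C7 cage bond breaks.
4. Bicyclooctenone ⇐ Diels–Alder reaction of a carvacrol-derived masked o-benzoquinone with (R)-p-tolyl vinyl sulfoxide (chiral ethylene equivalent), then desulfurisation and propenylcerium addition.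
5. Feature: ring B (C5–C10) carries C10–CH3 and C7–isopropyl in a 1,4 (p-cymene) relationship, so both can be bridgeheads of an arene-derived bicyclo[2.2.2]octene; ring B is formed first (from the arene), ring A second (step 8).

Key step: step 8

Assumption: the target is read as 1β,4α-dihydroxyeudesman-6β-yl (E)-cinnamate with 5α-H, 7α-H (7β-isopropyl) and 10β-CH3; eudesmane numbering and α/β (β = face of the C10 methyl) are used for all decalins.
Remark: carvacrol rather than its isomer thymol is the arene of choice, because its only free ortho position lies beside the isopropyl group; steps 1–3 therefore place the free phenol next to isopropyl and the methyl ether next to methyl, which puts the later carbinol carbon (C2) next to the isopropyl-bearing bridgehead (C7).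

Step 1
Reactants: 1 carvacrol (5-isopropyl-2-methylphenol)
Product: 2 2-hydroxy-6-isopropyl-3-methylbenzaldehyde
Conditions: MgCl2, Et3N, (CH2O)n, MeCN, reflux; aq. HCl work-up
Reagents that add atoms: paraformaldehyde (as formaldehyde), C=O
Why: Magnesium phenoxide-directed ortho-formylation (Casnati–Skattebøl reaction) delivers formaldehyde only ortho to the hydroxyl, and the single free ortho position of carvacrol is the one next to the isopropyl group, so the carbon that becomes the free phenol of 5 is fixed beside isopropyl without any regiochemical choice.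

Step 2
Reactants: 2 2-hydroxy-6-isopropyl-3-methylbenzaldehyde
Product: 3 6-isopropyl-2-methoxy-3-methylbenzaldehyde
Conditions: MeI, K2CO3, DMF, 40 °C
Reagents that add atoms: iodomethane, CI
Why: Williamson O-methylation of the phenoxide works on salicylaldehydes once carbonate in DMF breaks the internal hydrogen bond, and it marks the oxygen next to the ring methyl as the future ketal oxygen.

Step 3
Reactants: 3 6-isopropyl-2-methoxy-3-methylbenzaldehyde
Product: 5 6-isopropyl-2-methoxy-3-methylphenol, via aryl formate 4 (not isolated)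
Conditions: mCPBA, CH2Cl2, rt; then NaOH, MeOH/H2O, 0 °C; acidify
Reagents that add atoms: m-chloroperoxybenzoic acid, O=C(OO)c1cccc(Cl)c1
Why: Dakin-type Baeyer–Villiger oxidation, in which the electron-rich ortho-alkoxy aryl group migrates in the Criegee adduct in preference to hydrogen to give formate 4, whose saponification frees the phenol that sits next to isopropyl.

Step 4
Reactants: 5 6-isopropyl-2-methoxy-3-methylphenol
Product: 6 2-isopropyl-6,6-dimethoxy-5-methylcyclohexa-2,4-dien-1-one (masked o-benzoquinone)
Conditions: PhI(OAc)2, MeOH, 0 °C; solvent exchanged to CH2Cl2, used at once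
Reagents that add atoms: methanol, CO
Why: Oxidative dearomatisation of a 2-methoxyphenol with a hypervalent iodine reagent adds methanol at the methoxy-bearing carbon to give the o-quinone monoketal with its carbonyl next to the isopropyl-bearing diene terminus, and the alkyl groups on both diene termini should slow the self-dimerisation typical of unsubstituted masked o-benzoquinones.

Step 5
Reactants: 6 2-isopropyl-6,6-dimethoxy-5-methylcyclohexa-2,4-dien-1-one; 7 (R)-p-tolyl vinyl sulfoxide
Product: 8 (1S,4R,7R)-1-isopropyl-3,3-dimethoxy-4-methyl-7-[(R)-p-tolylsulfinyl]bicyclo[2.2.2]oct-5-en-2-one (sulfinyl group syn to the C5=C6 bridge; same bridgehead arrangement as 9)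
Conditions: 7 (3 equiv), CH2Cl2, 12 kbar, 40 °C; chromatographic separation of the sulfoxide diastereomers
Reagents that add atoms: none
Why: Diels–Alder [4+2] cycloaddition of a 2,4-cyclohexadienone with a vinyl sulfoxide as ethylene equivalent, run under pressure because both diene termini are fully substituted; the two bridgeheads are set together by the diene face that reacts, and since the sulfur stereocentre makes the adducts of the two faces diastereomers, the required bridgehead configuration (expected mainly as the 7-sulfinyl adduct 8) is secured by separation rather than by facial bias alone, while any regio- or endo/exo isomer of the same bridgehead sense converges in step 6.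

Step 6
Reactants: 8 (1S,4R,7R)-1-isopropyl-3,3-dimethoxy-4-methyl-7-[(R)-p-tolylsulfinyl]bicyclo[2.2.2]oct-5-en-2-one
Product: 9 (1R,4R)-1-isopropyl-3,3-dimethoxy-4-methylbicyclo[2.2.2]oct-5-en-2-one
Conditions: Raney Ni (W-2, deactivated in refluxing acetone), EtOH/acetone, rt → 50 °C
Reagents that add atoms: none
Why: Raney nickel hydrogenolysis of the C–S bond (reductive desulfurisation of a sulfoxide) removes the auxiliary without touching the bridgehead stereocentres, and on deactivated catalyst the bridging alkene, shielded by two quaternary bridgeheads, and the hindered non-enolisable ketone should survive.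

Step 7
Reactants: 9 (1R,4R)-1-isopropyl-3,3-dimethoxy-4-methylbicyclo[2.2.2]oct-5-en-2-one; 10 (E)-1-bromopropene
Product: 13 (1R,2S,4R)-1-isopropyl-3,3-dimethoxy-4-methyl-2-[(E)-prop-1-enyl]bicyclo[2.2.2]oct-5-en-2-ol (propenyl syn to the C5=C6 bridge), via (E)-prop-1-enyllithium 11 (not isolated), via (E)-prop-1-enylcerium dichloride 12 (not isolated)
Conditions: 10, t-BuLi (2 equiv), Et2O, −78 °C; CeCl3, THF, −78 °C; then 9, −78 → 0 °C; H2O
Reagents that add atoms: none
Why: Bromine–lithium exchange keeps the E geometry, transmetalation to cerium gives a weakly basic, oxophilic nucleophile suited to the hindered ketone, and 1,2-addition occurs on the carbonyl face beside the C5=C6 bridge, which lacks the inward hydrogens of the C7–C8 bridge, so the new C2 carbinol carries propenyl syn to the alkene bridge as the [3,3] shift requires.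

Step 8
Reactants: 13 (1R,2S,4R)-1-isopropyl-3,3-dimethoxy-4-methyl-2-[(E)-prop-1-enyl]bicyclo[2.2.2]oct-5-en-2-ol
Product: 16 cis-fused 1,1-dimethoxyeudesm-6-en-2-one (4α-CH3, 5β-H, 10β-CH3), via potassium alkoxide 14 (not isolated), via potassium enolate 15 (not isolated)
Conditions: KH, 18-crown-6, THF, 0 °C → rt (→ 60 °C if needed); aq. NH4Cl, −78 °C
Reagents that add atoms: none
Why: Deprotonation gives alkoxide 14, whose crown-ether-separated oxyanion weakens the adjacent C1–C2 cage bond and triggers a concerted anionic oxy-Cope [3,3] shift of the 1,5-diene Cβ=Cα–C2–C1–C6=C5: the C1–C2 bond breaks, the C5–Cβ bond (eudesmane C4–C5) forms, and enolate 15 (C2=C3) and the C6=C7 alkene appear; the closest known reaction is the anionic oxy-Cope rearrangement of 2-alkenylbicyclo[2.2.2]oct-5-en-2-ols from masked o-benzoquinone adducts to cis-decalin-2-ones. Ring A (C1–C5, C10) closes in this single pericyclic event through the six-centre boat array that the cage enforces, a sigmatropic six-membered closure at C4–C5 while the carbinol bridge opens. C5 is set because the new bond can only form on the face of the C5=C6 bridge that looks at the carbinol bridge, which puts H-5 cis to the C10 methyl, and C4 is set by the E geometry of the propenyl group, whose methyl sits on the outside of the boat (4α-CH3); C10 is carried over unchanged. The step needs the [3,3] shift to win over a [1,3] shift or fragmentation, which is secured by the syn placement of propenyl and alkene bridge from step 7, by the fully substituted isopropyl-bearing C1 that weakens the bond to be broken, and by the release of cage strain into a delocalised enolate. Protonation of 15 at C3 at low temperature gives ketone 16 without moving the trisubstituted alkene.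

Step 9
Reactants: 16 cis-fused 1,1-dimethoxyeudesm-6-en-2-one
Product: 18 cis-fused 1,1-dimethoxyeudesmane-2,6-diol (4α-CH3, 5β-H, 10β-CH3; mixture at C2, C6 and C7, with 6-OH and 7-H cis), via alkylborane 17 (not isolated)
Conditions: BH3·THF (4 equiv), THF, 0 °C → rt; then NaOH, 30% H2O2, 0 °C → rt
Reagents that add atoms: hydrogen peroxide, OO
Why: Hydroboration–oxidation, in which borane adds boron to the less substituted C6 of the trisubstituted alkene (anti-Markovnikov, syn addition) and also reduces the C2 ketone; since C2 and C6 are reoxidised and C7 is equilibrated in step 10, the configurations formed here do not matter.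

Step 10
Reactants: 18 cis-fused 1,1-dimethoxyeudesmane-2,6-diol
Product: 20 trans-fused 1,1-dimethoxyeudesmane-2,6-dione (4α-CH3, 5α-H, 7β-isopropyl, 10β-CH3), via cis-fused dione 19 (not isolated)
Conditions: Dess–Martin periodinane, NaHCO3, CH2Cl2, rt; then NaOMe (cat.), MeOH, rt
Reagents that add atoms: none
Why: Dess–Martin oxidation of both secondary alcohols followed by methoxide-mediated epimerisation at C5 and C7 through the C6 enolates (thermodynamic control); the trans-fused isomer with equatorial 7β-isopropyl should dominate because one chair–chair form of the cis isomer has a ring bond syn-axial to 1α-OMe and the other places 4α-CH3 syn-axial to C9.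

Step 11
Reactants: 20 trans-fused 1,1-dimethoxyeudesmane-2,6-dione
Product: 22 1,1-dimethoxy-2-(triethylsilyloxy)eudesm-2-en-6-one (4α-CH3, 5α-H, 7β-isopropyl, 10β-CH3), via lithium enolate 21 (not isolated)
Conditions: LiN(SiMe3)2 (1.05 equiv), THF, −78 °C; then Et3SiCl, Et3N, −78 → 0 °C
Reagents that add atoms: chlorotriethylsilane, CC[Si](Cl)(CC)CC
Why: Kinetic deprotonation with a hindered amide base takes the only α-methylene (C3) rather than the two hindered α-methines of the C6 ketone, and O-silylation of the lithium enolate gives the C2 enol silane, which masks the C2 carbonyl and prepares the dehydrogenation of step 13.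

Step 12
Reactants: 22 1,1-dimethoxy-2-(triethylsilyloxy)eudesm-2-en-6-one
Product: 23 1,1-dimethoxy-2-(triethylsilyloxy)eudesm-2-en-6β-ol
Conditions: LiAlH4, THF, −78 → 0 °C; Rochelle salt work-up
Reagents that add atoms: none
Why: Hydride reduction of the C6 ketone, in which the axial trajectory on the β face is blocked by the syn-axial C10 methyl, so hydride should arrive from the α face and give the axial 6β-alcohol, while the silyl enol ether and the ketal are inert to LiAlH4.

Step 13
Reactants: 23 1,1-dimethoxy-2-(triethylsilyloxy)eudesm-2-en-6β-ol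
Product: 24 6β-hydroxy-1,1-dimethoxyeudesm-3-en-2-one (5α-H, 7β-isopropyl, 10β-CH3)
Conditions: Pd(OAc)2 (1.1 equiv), MeCN, rt
Reagents that add atoms: none
Why: Saegusa–Ito oxidation, in which the enol silane transmetalates to a palladium enolate at C3 and β-hydride elimination of H-4 gives the Δ3-2-ketone, deliberately erasing the C4 stereocentre made in step 8.

Step 14
Reactants: 24 6β-hydroxy-1,1-dimethoxyeudesm-3-en-2-one
Product: 25 3α,4α-epoxy-6β-hydroxy-1,1-dimethoxyeudesman-2-one (4β-CH3)
Conditions: 30% H2O2, aq. NaOH, MeOH, 0 °C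
Reagents that add atoms: hydrogen peroxide, OO
Why: Weitz–Scheffer nucleophilic epoxidation, in which hydroperoxide adds to C4 from the α face because the β face is screened by the syn-axial C10 methyl and 6β-hydroxyl, and the enolate closes to the 3α,4α-epoxide; the free 6-hydroxyl offers no leaving group for vinylogous elimination.

Step 15
Reactants: 25 3α,4α-epoxy-6β-hydroxy-1,1-dimethoxyeudesman-2-one; 26 diethylphosphonoacetic acid
Product: 27 3α,4α-epoxy-1,1-dimethoxy-2-oxoeudesman-6β-yl (diethoxyphosphoryl)acetate
Conditions: 26, DCC, DMAP (cat.), CH2Cl2, 0 °C → rt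
Reagents that add atoms: none
Why: Carbodiimide (Steglich-type) esterification in which the phosphonoacetic acid is delivered through a small ketene-like acylating species, done now because the 6β-hydroxyl still has only the C10 methyl as a true syn-axial neighbour, and chosen because the phosphonoacetate survives the hydrogenation of step 17, which a cinnamate would not.

Step 16
Reactants: 27 3α,4α-epoxy-1,1-dimethoxy-2-oxoeudesman-6β-yl (diethoxyphosphoryl)acetate
Product: 28 4α-hydroxy-1,1-dimethoxyeudesm-2-en-6β-yl (diethoxyphosphoryl)acetate (4β-CH3)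
Conditions: N2H4·H2O (3 equiv), AcOH (cat.), MeOH, 0 °C → rt
Reagents that add atoms: none
Why: Wharton transposition, in which the C2 hydrazone opens the epoxide, loses dinitrogen and leaves the C2=C3 alkene with the oxygen still bound to C4, so the α-oxygen of the epoxide becomes the tertiary 4α-hydroxyl with 4β-methyl.

Step 17
Reactants: 28 4α-hydroxy-1,1-dimethoxyeudesm-2-en-6β-yl (diethoxyphosphoryl)acetate
Product: 29 4α-hydroxy-1,1-dimethoxyeudesman-6β-yl (diethoxyphosphoryl)acetate
Conditions: H2 (1 atm), Rh/Al2O3, EtOAc, rt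
Reagents that add atoms: none
Why: Heterogeneous hydrogenation of the cis-disubstituted C2=C3 alkene, with rhodium on alumina chosen to limit hydrogenolysis of the allylic C–O bonds at C1 and C4; no stereocentre is formed.

Step 18
Reactants: 29 4α-hydroxy-1,1-dimethoxyeudesman-6β-yl (diethoxyphosphoryl)acetate; 30 benzaldehyde
Product: 31 4α-hydroxy-1,1-dimethoxyeudesman-6β-yl (E)-cinnamate
Conditions: 30, LiCl, DBU, MeCN, rt
Reagents that add atoms: none
Why: Horner–Wadsworth–Emmons olefination under Masamune–Roush conditions gives the E-cinnamate from the stabilised phosphonate and an aryl aldehyde, and the mild base leaves the tertiary alcohol and the ketal alone.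

Step 19
Reactants: 31 4α-hydroxy-1,1-dimethoxyeudesman-6β-yl (E)-cinnamate
Product: 32 4α-hydroxy-1-oxoeudesman-6β-yl (E)-cinnamate
Conditions: TsOH·H2O (cat.), acetone/H2O, rt
Reagents that add atoms: water, O
Why: Acid-catalysed hydrolysis of the dimethyl ketal, helped by relief of crowding next to the quaternary C10, unmasks the C1 ketone under conditions mild enough for the cinnamate and the tertiary alcohol.

Step 20
Reactants: 32 4α-hydroxy-1-oxoeudesman-6β-yl (E)-cinnamate
Product: 33 1β,4α-dihydroxyeudesman-6β-yl (E)-cinnamate (CNP0114792.1)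
Conditions: NaBH4, MeOH, −20 → 0 °C
Reagents that add atoms: none
Why: Borohydride reduction of the C1 ketone by axial attack from the α face, the β face being crowded by the neighbouring axial C10 methyl, gives the equatorial 1β-alcohol, and the hindered cinnamate is not reduced at low temperature.

**Compound list**
1 | carvacrol (5-isopropyl-2-methylphenol) | Cc1ccc(C(C)C)cc1O | starting material
2 | 2-hydroxy-6-isopropyl-3-methylbenzaldehyde | Cc1ccc(C(C)C)c(C=O)c1O | intermediate
3 | 6-isopropyl-2-methoxy-3-methylbenzaldehyde | COc1c(C)ccc(C(C)C)c1C=O | intermediate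
4 | 6-isopropyl-2-methoxy-3-methylphenyl formate (not isolated) | COc1c(C)ccc(C(C)C)c1OC=O | intermediate
5 | 6-isopropyl-2-methoxy-3-methylphenol | COc1c(C)ccc(C(C)C)c1O | intermediate
6 | 2-isopropyl-6,6-dimethoxy-5-methylcyclohexa-2,4-dien-1-one | COC1(OC)C(C)=CC=C(C(C)C)C1=O | intermediate
7 | (R)-p-tolyl vinyl sulfoxide | C=C[S@@](=O)c1ccc(C)cc1 | starting material
8 | (1S,4R,7R)-1-isopropyl-3,3-dimethoxy-4-methyl-7-[(R)-p-tolylsulfinyl]bicyclo[2.2.2]oct-5-en-2-one | CC(C)[C@]12[C@H]([S@@](=O)c3ccc(C)cc3)C[C@](C)(C=C1)C(OC)(OC)C2=O | intermediate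
9 | (1R,4R)-1-isopropyl-3,3-dimethoxy-4-methylbicyclo[2.2.2]oct-5-en-2-one | CC(C)[C@]12CC[C@](C)(C=C1)C(OC)(OC)C2=O | intermediate
10 | (E)-1-bromopropene | C/C=C/Br | starting material
11 | (E)-prop-1-enyllithium (not isolated) | C/C=C/[Li] | intermediate
12 | (E)-prop-1-enylcerium dichloride (not isolated) | C/C=C/[Ce](Cl)Cl | intermediate
13 | (1R,2S,4R)-1-isopropyl-3,3-dimethoxy-4-methyl-2-[(E)-prop-1-enyl]bicyclo[2.2.2]oct-5-en-2-ol | CC(C)[C@]12CC[C@](C)(C=C1)C(OC)(OC)[C@]2(O)/C=C/C | intermediate
14 | potassium alkoxide of 13 (not isolated) | CC(C)[C@]12CC[C@](C)(C=C1)C(OC)(OC)[C@]2([O-])/C=C/C.[K+] | intermediate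
15 | potassium C2=C3 enolate of 16 (not isolated) | CC(C)C1=C[C@@H]2[C@H](C)C=C([O-])C(OC)(OC)[C@]2(C)CC1.[K+] | intermediate
16 | cis-fused 1,1-dimethoxyeudesm-6-en-2-one (4α-CH3, 5β-H, 10β-CH3) | CC(C)C1=C[C@@H]2[C@H](C)CC(=O)C(OC)(OC)[C@]2(C)CC1 | intermediate
17 | alkylborane from 16, drawn as the 6-boryl 2-boryloxy compound (not isolated; C2, C6, C7 unassigned) | CC(C)C1C(B)[C@@H]2[C@H](C)CC(OB)C(OC)(OC)[C@]2(C)CC1 | intermediate
18 | cis-fused 1,1-dimethoxyeudesmane-2,6-diol (C2, C6, C7 mixture) | CC(C)C1C(O)[C@@H]2[C@H](C)CC(O)C(OC)(OC)[C@]2(C)CC1 | intermediate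
19 | cis-fused 1,1-dimethoxyeudesmane-2,6-dione (5β-H; C7 mixture; not isolated) | CC(C)C1C(=O)[C@@H]2[C@H](C)CC(=O)C(OC)(OC)[C@]2(C)CC1 | intermediate
20 | trans-fused 1,1-dimethoxyeudesmane-2,6-dione (4α-CH3, 5α-H, 7β-isopropyl, 10β-CH3) | CC(C)[C@@H]1CC[C@@]2(C)C(OC)(OC)C(=O)C[C@@H](C)[C@@H]2C1=O | intermediate
21 | lithium C2=C3 enolate of 20 (not isolated) | CC(C)[C@@H]1CC[C@@]2(C)C(OC)(OC)C([O-])=C[C@@H](C)[C@@H]2C1=O.[Li+] | intermediate
22 | 1,1-dimethoxy-2-(triethylsilyloxy)eudesm-2-en-6-one | CC(C)[C@@H]1CC[C@@]2(C)C(OC)(OC)C(O[Si](CC)(CC)CC)=C[C@@H](C)[C@@H]2C1=O | intermediate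
23 | 1,1-dimethoxy-2-(triethylsilyloxy)eudesm-2-en-6β-ol | CC(C)[C@@H]1CC[C@@]2(C)C(OC)(OC)C(O[Si](CC)(CC)CC)=C[C@@H](C)[C@@H]2[C@@H]1O | intermediate
24 | 6β-hydroxy-1,1-dimethoxyeudesm-3-en-2-one | CC(C)[C@@H]1CC[C@@]2(C)C(OC)(OC)C(=O)C=C(C)[C@@H]2[C@@H]1O | intermediate
25 | 3α,4α-epoxy-6β-hydroxy-1,1-dimethoxyeudesman-2-one | CC(C)[C@@H]1CC[C@@]2(C)C(OC)(OC)C(=O)[C@H]3O[C@@]3(C)[C@@H]2[C@@H]1O | intermediate
26 | diethylphosphonoacetic acid | CCOP(=O)(CC(=O)O)OCC | starting material
27 | 3α,4α-epoxy-1,1-dimethoxy-2-oxoeudesman-6β-yl (diethoxyphosphoryl)acetate | CC(C)[C@@H]1CC[C@@]2(C)C(OC)(OC)C(=O)[C@H]3O[C@@]3(C)[C@@H]2[C@@H]1OC(=O)CP(=O)(OCC)OCC | intermediate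
28 | 4α-hydroxy-1,1-dimethoxyeudesm-2-en-6β-yl (diethoxyphosphoryl)acetate | CC(C)[C@@H]1CC[C@@]2(C)C(OC)(OC)C=C[C@@](C)(O)[C@@H]2[C@@H]1OC(=O)CP(=O)(OCC)OCC | intermediate
29 | 4α-hydroxy-1,1-dimethoxyeudesman-6β-yl (diethoxyphosphoryl)acetate | CC(C)[C@@H]1CC[C@@]2(C)C(OC)(OC)CC[C@@](C)(O)[C@@H]2[C@@H]1OC(=O)CP(=O)(OCC)OCC | intermediate
30 | benzaldehyde | O=Cc1ccccc1 | starting material
31 | 4α-hydroxy-1,1-dimethoxyeudesman-6β-yl (E)-cinnamate | CC(C)[C@@H]1CC[C@@]2(C)C(OC)(OC)CC[C@@](C)(O)[C@@H]2[C@@H]1OC(=O)/C=C/c1ccccc1 | intermediate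
32 | 4α-hydroxy-1-oxoeudesman-6β-yl (E)-cinnamate | CC(C)[C@@H]1CC[C@@]2(C)C(=O)CC[C@@](C)(O)[C@@H]2[C@@H]1OC(=O)/C=C/c1ccccc1 | intermediate
33 | 1β,4α-dihydroxyeudesman-6β-yl (E)-cinnamate (CNP0114792.1) | CC(C)[C@@H]1CC[C@@]2(C)[C@H](O)CC[C@@](C)(O)[C@@H]2[C@@H]1OC(=O)/C=C/c1ccccc1 | target

**Totals**
Total step count: 20. Longest linear sequence: 20 steps (1 → 33); 7, 10, 26 and 30 enter as purchased reagents.

**Steps most likely to fail**

Step 5 (Diels–Alder). Bond formation at two fully substituted diene termini with a weak dienophile may be too slow even under pressure. Heating could cause loss of sulfenic acid from the adducts. A weak facial bias could leave diastereomer mixtures that are hard to separate and assign. The fallback sets out from 6 and comes back at 9. Compound 6 is heated with phenyl vinyl sulfide, an electron-rich dienophile of the kind that adds readily to masked o-benzoquinones (toluene, 80–100 °C), to give rac-1-isopropyl-3,3-dimethoxy-4-methyl-7-(phenylsulfanyl)bicyclo[2.2.2]oct-5-en-2-one F1. Raney Ni then gives rac-1-isopropyl-3,3-dimethoxy-4-methylbicyclo[2.2.2]oct-5-en-2-one F2. Addition of lithiated (S)-N,S-dimethyl-S-phenylsulfoximine (n-BuLi, THF, −78 °C) gives two diastereomeric carbinols that are separated by chromatography. The one built on the (1R,4R) skeleton, the β-hydroxysulfoximine adduct F3, is heated (toluene, 110 °C) to release 9 and the sulfoximine.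

Step 8 (key step). The [3,3] shift at the methyl-bearing propenyl terminus may be slow enough that alkoxide-driven cleavage of the cage without re-closure, or a [1,3] shift, takes over. The fallback sets out from 13 and comes back at 16, and replaces charge acceleration by the neutral sigmatropic variant so that no alkoxide is present. Silylation (Me3SiOTf, Et3N, CH2Cl2, −78 °C) gives the trimethylsilyl ether F4. Thermolysis (diphenyl ether, 230–250 °C, sealed, or flash vacuum pyrolysis) effects the siloxy-Cope shift to the trimethylsilyl enol ether F5. K2CO3 in MeOH cleaves this to 16.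

Step 16 (Wharton transposition). Hydrazone formation at the C2 carbonyl, flanked by the ketal and the epoxide, may be slow, and hydrazine may meanwhile cleave the 6β-ester. The fallback sets out from 27 and comes back at 28, and avoids hydrazine by a radical epoxide fragmentation. NaBH4 (MeOH, 0 °C) reduces the C2 ketone to the epoxy alcohol F6 (either C2 epimer serves). PhOC(S)Cl, DMAP and pyridine give the O-phenyl thionocarbonate F7. Bu3SnH with AIBN (toluene, 80 °C) generates the C2 radical, which opens the adjacent epoxide to the C2=C3 alkene and a C4 alkoxyl radical that takes hydrogen from the stannane, giving 28 with the 4α-oxygen retained.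

**Further compounds**
F1 | step 5 | rac-1-isopropyl-3,3-dimethoxy-4-methyl-7-(phenylsulfanyl)bicyclo[2.2.2]oct-5-en-2-one | CC(C)C12C(Sc3ccccc3)CC(C)(C=C1)C(OC)(OC)C2=O
F2 | step 5 | rac-1-isopropyl-3,3-dimethoxy-4-methylbicyclo[2.2.2]oct-5-en-2-one | CC(C)C12CCC(C)(C=C1)C(OC)(OC)C2=O
F3 | step 5 | (1R,2S,4R)-1-isopropyl-3,3-dimethoxy-4-methyl-2-{[(S)-N-methyl-S-phenylsulfonimidoyl]methyl}bicyclo[2.2.2]oct-5-en-2-ol | CC(C)[C@]12CC[C@](C)(C=C1)C(OC)(OC)[C@]2(O)C[S@@](=O)(=NC)c3ccccc3
F4 | step 8 | trimethylsilyl ether of 13 | CC(C)[C@]12CC[C@](C)(C=C1)C(OC)(OC)[C@]2(O[Si](C)(C)C)/C=C/C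
F5 | step 8 | cis-fused 1,1-dimethoxy-2-(trimethylsilyloxy)eudesma-2,6-diene (4α-CH3, 5β-H, 10β-CH3) | CC(C)C1=C[C@@H]2[C@H](C)C=C(O[Si](C)(C)C)C(OC)(OC)[C@]2(C)CC1
F6 | step 16 | 3α,4α-epoxy-2-hydroxy-1,1-dimethoxyeudesman-6β-yl (diethoxyphosphoryl)acetate (C2 unassigned) | CC(C)[C@@H]1CC[C@@]2(C)C(OC)(OC)C(O)[C@H]3O[C@@]3(C)[C@@H]2[C@@H]1OC(=O)CP(=O)(OCC)OCC
F7 | step 16 | 3α,4α-epoxy-1,1-dimethoxy-2-(phenoxythiocarbonyloxy)eudesman-6β-yl (diethoxyphosphoryl)acetate | CC(C)[C@@H]1CC[C@@]2(C)C(OC)(OC)C(OC(=S)Oc3ccccc3)[C@H]4O[C@@]4(C)[C@@H]2[C@@H]1OC(=O)CP(=O)(OCC)OCC
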